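**Plan**

- Ring atoms are named as in carotenoids: C1 = CMe2, C2, C3 = C–O, C4, C5 = C–Me, C6 = carbon that carries the chain. The retrosynthesis cuts the butenolide Cα–vinyl bond (Stille), the lactone C–O and Cβ–Cγ bonds (tandem Sonogashira–lactonization on (E)-2,3-dibromoacrylic acid), one chain alkene (Horner–Wadsworth–Emmons) and the ring A C6–alkyne bond (Sonogashira). In both rings it then cuts C5–C6 (sulfone-to-nitrile closure) and, together, C1–C2 and C4–C5.
- Enabling feature: rings A and B are the same (3R)-3-oxy-1,1,5-trimethylcyclohexane. Its C3 carbinol flanked by the C2 and C4 methylenes is an epichlorohydrin unit. C1 is the carbanion carbon of isobutyronitrile, whose nitrile carbon is C6. C5 is a sulfonyl carbanion carbon.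
- Forward: three-component union on (S)-epichlorohydrin, ring closure at C5–C6, desulfonylation, and one enol triflate that feeds both rings. Ring A: acetate, Sonogashira, chain growth to a terminal polyenyne. Ring B: carbonylation, epoxidation, alkyne, vinylstannane.
- End game: the terminal alkyne and dibromoacrylic acid give the Z bromobutenolide, and a final Stille coupling attaches ring B.
- Stereochemistry: C3 of both rings comes from (S)-epichlorohydrin. The ring B epoxide (C5, C6) comes from Sharpless epoxidation with D-(−)-diethyl tartrate. E alkenes come from the E enynol, the Wittig and Horner–Wadsworth–Emmons steps and syn hydrostannation. The Z ylidene comes from anti addition of the carboxylate to the alkyne.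

Key step: step 1

Remark: the sulfone-bearing centre (C5) is carried as a mixture of epimers up to the enol triflate, where it becomes trigonal.

**Route**

Step 1
Reactants: 1 isobutyronitrile; 2 (S)-epichlorohydrin; 3 ethyl phenyl sulfone
Product: 6 (4S)-4-hydroxy-2,2-dimethyl-6-(phenylsulfonyl)heptanenitrile (both epimers at the sulfone carbon), via lithium chlorohydrinate 4 (not isolated), via epoxynitrile 5 (not isolated)
Conditions: 1, LiN(iPr)2, THF, −78 °C; add 2, −78 °C, then 23 °C; recool to −78 °C, add PhSO2CH(Li)CH3 (from 3, n-BuLi, THF), DMPU, −78 → 23 °C; H2O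
Reagents that add atoms: none
Why: Lithiated 1 opens the strained epoxide of 2 at its CH2 terminus (C1–C2 bond), the chlorohydrinate 4 closes on warming by 3-exo-tet displacement of chloride to the new epoxide 5, and the α-sulfonyl carbanion of 3 opens 5 at its terminal CH2 (C4–C5 bond), so epichlorohydrin serves as a chiral three-carbon linchpin between two different carbanions in one flask. The closest known reaction type is the one-flask bis-alkylation of epichlorohydrin by two carbanions, each half being a standard epoxide opening by a nitrile or sulfone anion. No ring is closed in this operation; the carbocycle is closed in step 3 through C5–C6. The C3 stereocentre is taken unchanged from (S)-2 because none of its bonds is broken, and the order of addition (first nucleophile on the epoxide carbon, second on the former CH2Cl carbon) fixes which enantiomer of the ring results. The step needs chemoselectivity between the two electrophilic sites and the two nucleophiles: the chlorohydrinate persists at −78 °C, so no epoxide is present while the nitrile anion is, and alkylated 1 has no α-hydrogen, so no cyclopropane can form. The new C5 centre need not be controlled because step 5 removes it.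

Step 2
Reactants: 6 (4S)-4-hydroxy-2,2-dimethyl-6-(phenylsulfonyl)heptanenitrile
Product: 7 (4S)-4-[(tert-butyldimethylsilyl)oxy]-2,2-dimethyl-6-(phenylsulfonyl)heptanenitrile
Conditions: TBSCl, imidazole, DMF, 23 °C
Reagents that add atoms: tert-butyldimethylsilyl chloride, CC(C)(C)[Si](C)(C)Cl
Why: Standard silylation protects the secondary alcohol so that no alkoxide can add to the nitrile in step 3.

Step 3
Reactants: 7 (4S)-4-[(tert-butyldimethylsilyl)oxy]-2,2-dimethyl-6-(phenylsulfonyl)heptanenitrile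
Product: 9 (4S)-4-[(tert-butyldimethylsilyl)oxy]-2,2,6-trimethyl-6-(phenylsulfonyl)cyclohexan-1-one, via cyclic ketimine 8 (not isolated)
Conditions: LiN(iPr)2, THF, −78 → 0 °C; then AcOH, H2O, THF, 23 °C
Reagents that add atoms: water, O
Why: Deprotonation α to the sulfone (the only acidic C–H) and 6-exo-dig addition of the carbanion to the nitrile (Thorpe–Ziegler-type cyclization) close the ring at C5–C6, and buffered aqueous acid should hydrolyse ketimine 8 without cleaving the silyl ether.

Step 4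
Reactants: 9 (4S)-4-[(tert-butyldimethylsilyl)oxy]-2,2,6-trimethyl-6-(phenylsulfonyl)cyclohexan-1-one
Product: 10 (4R)-4-[(tert-butyldimethylsilyl)oxy]-2,2,6-trimethylcyclohexan-1-one (both C6 epimers)
Conditions: SmI2, THF–MeOH, −78 °C
Reagents that add atoms: none
Why: Reductive desulfonylation of an α-sulfonyl ketone (two single-electron transfers give the enolate, which is protonated) removes the activating group.

Step 5
Reactants: 10 (4R)-4-[(tert-butyldimethylsilyl)oxy]-2,2,6-trimethylcyclohexan-1-one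
Product: 11 (4R)-4-[(tert-butyldimethylsilyl)oxy]-2,6,6-trimethylcyclohex-1-en-1-yl trifluoromethanesulfonate
Conditions: LiN(iPr)2, THF, −78 → 0 °C; PhNTf2, 0 → 23 °C
Reagents that add atoms: N-phenylbis(trifluoromethanesulfonimide), O=S(=O)(N(c1ccccc1)S(=O)(=O)C(F)(F)F)C(F)(F)F
Why: The ketone has a single enolizable position, so enolate formation and O-triflation give one enol triflate with the C5=C6 double bond of the target; this compound is the branch point for rings A and B.

Step 6
Reactants: 11 (4R)-4-[(tert-butyldimethylsilyl)oxy]-2,6,6-trimethylcyclohex-1-en-1-yl trifluoromethanesulfonate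
Product: 12 (4R)-4-hydroxy-2,6,6-trimethylcyclohex-1-en-1-yl trifluoromethanesulfonate
Conditions: HF·pyridine, THF, 0 → 23 °C
Reagents that add atoms: none
Why: Acidic fluoride desilylation leaves the vinyl triflate untouched.

Step 7
Reactants: 12 (4R)-4-hydroxy-2,6,6-trimethylcyclohex-1-en-1-yl trifluoromethanesulfonate
Product: 13 (1R)-3,5,5-trimethyl-4-{[(trifluoromethyl)sulfonyl]oxy}cyclohex-3-en-1-yl acetate
Conditions: Ac2O, pyridine, DMAP (cat.), CH2Cl2, 23 °C
Reagents that add atoms: acetic anhydride, CC(=O)OC(C)=O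
Why: DMAP-catalysed acetylation installs the acetate of the target with retention at C3.

Step 8
Reactants: 14 (2E)-3-methylpent-2-en-4-yn-1-ol
Product: 15 (2E)-3-methylpent-2-en-4-ynal
Conditions: MnO2, CH2Cl2, 23 °C
Reagents that add atoms: none
Why: Allylic oxidation with MnO2 stops at the aldehyde and preserves the E alkene.

Step 9
Reactants: 15 (2E)-3-methylpent-2-en-4-ynal
Product: 16 (2E,4E)-5-methylhepta-2,4-dien-6-ynal
Conditions: Ph3P=CHCHO (1.05 equiv), toluene, 70 °C
Reagents that add atoms: (triphenylphosphoranylidene)acetaldehyde, O=CC=P(c1ccccc1)(c1ccccc1)c1ccccc1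
Why: Wittig two-carbon homologation with a stabilized ylide gives the E enal.

Step 10
Reactants: 13 (1R)-3,5,5-trimethyl-4-{[(trifluoromethyl)sulfonyl]oxy}cyclohex-3-en-1-yl acetate; 16 (2E,4E)-5-methylhepta-2,4-dien-6-ynal
Product: 17 (1R)-3,5,5-trimethyl-4-[(3E,5E)-3-methyl-7-oxohepta-3,5-dien-1-yn-1-yl]cyclohex-3-en-1-yl acetate
Conditions: Pd(PPh3)4 (5 mol %), CuI (10 mol %), Et3N, DMF, 23–45 °C, dark
Reagents that add atoms: none
Why: Sonogashira coupling of the vinyl triflate with the terminal alkyne forms the C6–alkyne bond and gives the ring-conjugated enyne directly.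

Step 11
Reactants: 14 (2E)-3-methylpent-2-en-4-yn-1-ol
Product: 18 diethyl [(2E)-3-methylpent-2-en-4-yn-1-yl]phosphonate
Conditions: ZnI2, P(OEt)3, THF, reflux
Reagents that add atoms: triethyl phosphite, CCOP(OCC)OCC
Why: ZnI2-mediated one-flask Arbuzov-type conversion of an allylic alcohol into the primary allylic phosphonate.

Step 12
Reactants: 17 (1R)-3,5,5-trimethyl-4-[(3E,5E)-3-methyl-7-oxohepta-3,5-dien-1-yn-1-yl]cyclohex-3-en-1-yl acetate; 18 diethyl [(2E)-3-methylpent-2-en-4-yn-1-yl]phosphonate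
Product: 19 (1R)-4-[(3E,5E,7E,9E)-3,10-dimethyldodeca-3,5,7,9-tetraene-1,11-diyn-1-yl]-3,5,5-trimethylcyclohex-3-en-1-yl acetate
Conditions: 18, LiN(SiMe3)2 (1.0 equiv), THF, −78 °C; add 17, −78 → 0 °C, dark
Reagents that add atoms: none
Why: Horner–Wadsworth–Emmons olefination of the allylic phosphonate anion (its C–H is more acidic than the alkyne C–H) with the aldehyde should give the new disubstituted alkene with E selectivity.

Step 13
Reactants: 20 propiolic acid
Product: 21 (2E)-2,3-dibromoprop-2-enoic acid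
Conditions: Br2, CHCl3, 0 → 23 °C, dark
Reagents that add atoms: bromine, BrBr
Why: Anti addition of bromine to the alkyne gives the E dibromide, in which the β-bromine is cis to the carboxyl group.

Step 14
Reactants: 19 (1R)-4-[(3E,5E,7E,9E)-3,10-dimethyldodeca-3,5,7,9-tetraene-1,11-diyn-1-yl]-3,5,5-trimethylcyclohex-3-en-1-yl acetate; 21 (2E)-2,3-dibromoprop-2-enoic acid
Product: 23 (1R)-4-[(3E,5E,7E,9E,11Z)-11-(4-bromo-5-oxofuran-2(5H)-ylidene)-3,10-dimethylundeca-3,5,7,9-tetraen-1-yn-1-yl]-3,5,5-trimethylcyclohex-3-en-1-yl acetate, via enynoic acid 22 (not isolated)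
Conditions: PdCl2(PPh3)2 (5 mol %), CuI (10 mol %), Et3N, MeCN, 23 °C, dark
Reagents that add atoms: none
Why: Sonogashira coupling at the more reactive β C–Br bond followed by anti addition of the carboxylate to the metal-activated alkyne (5-exo-dig) gives the Z γ-ylidene butenolide in one operation (tandem cross-coupling–lactonization).

Step 15
Reactants: 11 (4R)-4-[(tert-butyldimethylsilyl)oxy]-2,6,6-trimethylcyclohex-1-en-1-yl trifluoromethanesulfonate
Product: 24 methyl (4R)-4-[(tert-butyldimethylsilyl)oxy]-2,6,6-trimethylcyclohex-1-ene-1-carboxylate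
Conditions: Pd(OAc)2 (5 mol %), PPh3, CO (1 atm), MeOH, Et3N, DMF, 60 °C
Reagents that add atoms: carbon monoxide, [C-]#[O+]; methanol, CO
Why: Palladium-catalysed methoxycarbonylation of the vinyl triflate adds the one-carbon handle at C6.

Step 16
Reactants: 24 methyl (4R)-4-[(tert-butyldimethylsilyl)oxy]-2,6,6-trimethylcyclohex-1-ene-1-carboxylate
Product: 25 [(4R)-4-[(tert-butyldimethylsilyl)oxy]-2,6,6-trimethylcyclohex-1-en-1-yl]methanol
Conditions: iBu2AlH, CH2Cl2, −78 → 0 °C; Rochelle salt work-up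
Reagents that add atoms: none
Why: Hydride reduction of the conjugated ester gives the allylic alcohol needed to direct the epoxidation.

Step 17
Reactants: 25 [(4R)-4-[(tert-butyldimethylsilyl)oxy]-2,6,6-trimethylcyclohex-1-en-1-yl]methanol
Product: 26 [(1R,4S,6R)-4-[(tert-butyldimethylsilyl)oxy]-2,2,6-trimethyl-7-oxabicyclo[4.1.0]heptan-1-yl]methanol
Conditions: Ti(OiPr)4 (10 mol %), D-(−)-diethyl tartrate (12 mol %), t-BuOOH, 4 Å MS, CH2Cl2, −20 °C
Reagents that add atoms: tert-butyl hydroperoxide, CC(C)(C)OO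
Why: Sharpless asymmetric epoxidation under reagent control; D-(−)-diethyl tartrate (the antipode of the tartrate that gives (2S)-epoxy alcohols from simple allylic alcohols) should deliver oxygen to the face anti to the C3 silyloxy group and so set C5 and C6 of ring B.

Step 18
Reactants: 26 [(1R,4S,6R)-4-[(tert-butyldimethylsilyl)oxy]-2,2,6-trimethyl-7-oxabicyclo[4.1.0]heptan-1-yl]methanol
Product: 27 (1S,4S,6R)-4-[(tert-butyldimethylsilyl)oxy]-2,2,6-trimethyl-7-oxabicyclo[4.1.0]heptane-1-carbaldehyde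
Conditions: (Pr4N)RuO4 (5 mol %), N-methylmorpholine N-oxide, 4 Å MS, CH2Cl2, 23 °C
Reagents that add atoms: none
Why: Ley–Griffith oxidation gives the non-enolizable epoxy aldehyde without touching the epoxide.

Step 19
Reactants: 27 (1S,4S,6R)-4-[(tert-butyldimethylsilyl)oxy]-2,2,6-trimethyl-7-oxabicyclo[4.1.0]heptane-1-carbaldehyde
Product: 28 (1R,4S,6R)-4-[(tert-butyldimethylsilyl)oxy]-1-ethynyl-2,2,6-trimethyl-7-oxabicyclo[4.1.0]heptane
Conditions: dimethyl (1-diazo-2-oxopropyl)phosphonate, K2CO3, MeOH, 0 → 23 °C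
Reagents that add atoms: dimethyl (1-diazo-2-oxopropyl)phosphonate, COP(=O)(OC)C(=[N+]=[N-])C(C)=O
Why: Seyferth–Gilbert homologation with the Ohira–Bestmann reagent converts the aldehyde, which has no α-hydrogen, into the terminal alkyne.

Step 20
Reactants: 28 (1R,4S,6R)-4-[(tert-butyldimethylsilyl)oxy]-1-ethynyl-2,2,6-trimethyl-7-oxabicyclo[4.1.0]heptane
Product: 29 (1R,4S,6R)-1-ethynyl-2,2,6-trimethyl-7-oxabicyclo[4.1.0]heptan-4-ol
Conditions: Bu4NF, THF, 23 °C
Reagents that add atoms: none
Why: Fluoride desilylation frees the ring B hydroxyl before the coupling steps; the epoxide and alkyne are inert.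

Step 21
Reactants: 29 (1R,4S,6R)-1-ethynyl-2,2,6-trimethyl-7-oxabicyclo[4.1.0]heptan-4-ol
Product: 30 (1S,4S,6R)-2,2,6-trimethyl-1-[(E)-2-(tributylstannyl)ethenyl]-7-oxabicyclo[4.1.0]heptan-4-ol
Conditions: Bu3SnH, PdCl2(PPh3)2 (2 mol %), THF, 0 → 23 °C
Reagents that add atoms: tributyltin hydride, CCCC[SnH](CCCC)CCCC
Why: Palladium-catalysed syn hydrostannation should place tin on the terminal carbon (the quaternary propargylic centre blocks the internal position) and give the E vinylstannane.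

Step 22
Reactants: 23 (1R)-4-[(3E,5E,7E,9E,11Z)-11-(4-bromo-5-oxofuran-2(5H)-ylidene)-3,10-dimethylundeca-3,5,7,9-tetraen-1-yn-1-yl]-3,5,5-trimethylcyclohex-3-en-1-yl acetate; 30 (1S,4S,6R)-2,2,6-trimethyl-1-[(E)-2-(tributylstannyl)ethenyl]-7-oxabicyclo[4.1.0]heptan-4-ol
Product: 31 the target, (3S,5R,6S,3'R)-pyrrhoxanthin
Conditions: Pd2(dba)3 (2.5 mol %), AsPh3 (20 mol %), DMF, 23–40 °C, dark
Reagents that add atoms: none
Why: Stille coupling with retention of both alkene geometries joins the two halves under neutral conditions that should tolerate the epoxide, acetate, free hydroxyl and polyene.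

**Compound list**

1 | isobutyronitrile | CC(C)C#N | starting material
2 | (S)-epichlorohydrin | ClC[C@@H]1CO1 | starting material
3 | ethyl phenyl sulfone | CCS(=O)(=O)c1ccccc1 | starting material
4 | lithium (2S)-1-chloro-4-cyano-4-methylpentan-2-olate | N#CC(C)(C)C[C@H]([O-])CCl.[Li+] | intermediate
5 | 2,2-dimethyl-3-[(2S)-oxiran-2-yl]propanenitrile | N#CC(C)(C)C[C@H]1CO1 | intermediate
6 | (4S)-4-hydroxy-2,2-dimethyl-6-(phenylsulfonyl)heptanenitrile | N#CC(C)(C)C[C@H](O)CC(C)S(=O)(=O)c1ccccc1 | intermediate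
7 | (4S)-4-[(tert-butyldimethylsilyl)oxy]-2,2-dimethyl-6-(phenylsulfonyl)heptanenitrile | N#CC(C)(C)C[C@H](O[Si](C)(C)C(C)(C)C)CC(C)S(=O)(=O)c1ccccc1 | intermediate
8 | (4S)-4-[(tert-butyldimethylsilyl)oxy]-2,2,6-trimethyl-6-(phenylsulfonyl)cyclohexan-1-imine | N=C1C(C)(S(=O)(=O)c2ccccc2)C[C@@H](O[Si](C)(C)C(C)(C)C)CC1(C)C | intermediate
9 | (4S)-4-[(tert-butyldimethylsilyl)oxy]-2,2,6-trimethyl-6-(phenylsulfonyl)cyclohexan-1-one | O=C1C(C)(S(=O)(=O)c2ccccc2)C[C@@H](O[Si](C)(C)C(C)(C)C)CC1(C)C | intermediate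
10 | (4R)-4-[(tert-butyldimethylsilyl)oxy]-2,2,6-trimethylcyclohexan-1-one | O=C1C(C)C[C@@H](O[Si](C)(C)C(C)(C)C)CC1(C)C | intermediate
11 | (4R)-4-[(tert-butyldimethylsilyl)oxy]-2,6,6-trimethylcyclohex-1-en-1-yl trifluoromethanesulfonate | FC(F)(F)S(=O)(=O)OC1=C(C)C[C@@H](O[Si](C)(C)C(C)(C)C)CC1(C)C | intermediate
12 | (4R)-4-hydroxy-2,6,6-trimethylcyclohex-1-en-1-yl trifluoromethanesulfonate | FC(F)(F)S(=O)(=O)OC1=C(C)C[C@@H](O)CC1(C)C | intermediate
13 | (1R)-3,5,5-trimethyl-4-{[(trifluoromethyl)sulfonyl]oxy}cyclohex-3-en-1-yl acetate | CC(=O)O[C@@H]1CC(C)=C(OS(=O)(=O)C(F)(F)F)C(C)(C)C1 | intermediate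
14 | (2E)-3-methylpent-2-en-4-yn-1-ol | C#C/C(C)=C/CO | starting material
15 | (2E)-3-methylpent-2-en-4-ynal | C#C/C(C)=C/C=O | intermediate
16 | (2E,4E)-5-methylhepta-2,4-dien-6-ynal | C#C/C(C)=C/C=C/C=O | intermediate
17 | (1R)-3,5,5-trimethyl-4-[(3E,5E)-3-methyl-7-oxohepta-3,5-dien-1-yn-1-yl]cyclohex-3-en-1-yl acetate | CC(=O)O[C@@H]1CC(C)=C(C#C/C(C)=C/C=C/C=O)C(C)(C)C1 | intermediate
18 | diethyl [(2E)-3-methylpent-2-en-4-yn-1-yl]phosphonate | C#C/C(C)=C/CP(=O)(OCC)OCC | intermediate
19 | (1R)-4-[(3E,5E,7E,9E)-3,10-dimethyldodeca-3,5,7,9-tetraene-1,11-diyn-1-yl]-3,5,5-trimethylcyclohex-3-en-1-yl acetate | CC(=O)O[C@@H]1CC(C)=C(C#C/C(C)=C/C=C/C=C/C=C(C)/C#C)C(C)(C)C1 | intermediate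
20 | propiolic acid | C#CC(=O)O | starting material
21 | (2E)-2,3-dibromoprop-2-enoic acid | Br/C=C(/Br)C(=O)O | intermediate
22 | (2E,6E,8E,10E,12E)-15-[(4R)-4-acetoxy-2,6,6-trimethylcyclohex-1-en-1-yl]-2-bromo-6,13-dimethylpentadeca-2,6,8,10,12-pentaene-4,14-diynoic acid | OC(=O)/C(Br)=C\C#C/C(C)=C/C=C/C=C/C=C(C)/C#CC1=C(C)C[C@@H](OC(C)=O)CC1(C)C | intermediate
23 | (1R)-4-[(3E,5E,7E,9E,11Z)-11-(4-bromo-5-oxofuran-2(5H)-ylidene)-3,10-dimethylundeca-3,5,7,9-tetraen-1-yn-1-yl]-3,5,5-trimethylcyclohex-3-en-1-yl acetate | CC(=O)O[C@@H]1CC(C)=C(C#C/C(C)=C/C=C/C=C/C=C(C)/C=C2C=C(Br)C(=O)O/2)C(C)(C)C1 | intermediate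
24 | methyl (4R)-4-[(tert-butyldimethylsilyl)oxy]-2,6,6-trimethylcyclohex-1-ene-1-carboxylate | COC(=O)C1=C(C)C[C@@H](O[Si](C)(C)C(C)(C)C)CC1(C)C | intermediate
25 | [(4R)-4-[(tert-butyldimethylsilyl)oxy]-2,6,6-trimethylcyclohex-1-en-1-yl]methanol | OCC1=C(C)C[C@@H](O[Si](C)(C)C(C)(C)C)CC1(C)C | intermediate
26 | [(1R,4S,6R)-4-[(tert-butyldimethylsilyl)oxy]-2,2,6-trimethyl-7-oxabicyclo[4.1.0]heptan-1-yl]methanol | OC[C@@]12O[C@]1(C)C[C@@H](O[Si](C)(C)C(C)(C)C)CC2(C)C | intermediate
27 | (1S,4S,6R)-4-[(tert-butyldimethylsilyl)oxy]-2,2,6-trimethyl-7-oxabicyclo[4.1.0]heptane-1-carbaldehyde | O=C[C@@]12O[C@]1(C)C[C@@H](O[Si](C)(C)C(C)(C)C)CC2(C)C | intermediate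
28 | (1R,4S,6R)-4-[(tert-butyldimethylsilyl)oxy]-1-ethynyl-2,2,6-trimethyl-7-oxabicyclo[4.1.0]heptane | C#C[C@@]12O[C@]1(C)C[C@@H](O[Si](C)(C)C(C)(C)C)CC2(C)C | intermediate
29 | (1R,4S,6R)-1-ethynyl-2,2,6-trimethyl-7-oxabicyclo[4.1.0]heptan-4-ol | C#C[C@@]12O[C@]1(C)C[C@@H](O)CC2(C)C | intermediate
30 | (1S,4S,6R)-2,2,6-trimethyl-1-[(E)-2-(tributylstannyl)ethenyl]-7-oxabicyclo[4.1.0]heptan-4-ol | CCCC[Sn](CCCC)(CCCC)/C=C/[C@@]12O[C@]1(C)C[C@@H](O)CC2(C)C | intermediate
31 | (3S,5R,6S,3'R)-pyrrhoxanthin | CC(=O)O[C@@H]1CC(C)=C(C#C/C(C)=C/C=C/C=C/C=C(C)/C=C2C=C(/C=C/[C@@]34O[C@]3(C)C[C@@H](O)CC4(C)C)C(=O)O/2)C(C)(C)C1 | target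

**Summary**

Total step count: 22. Longest linear sequence: 13 steps (steps 1–5, 15–21, 22).

Steps most likely to fail:

Step 1. The nitrile anion may add twice to the re-formed epoxide, direct displacement of chloride may erode enantiopurity, or the alkoxide may add to the nitrile. The fallback sets out from 1 and 2 and returns at 7. The adduct of lithiated 1 and 2 is quenched with acetic acid at −78 °C, before any epoxide can re-form, to give the chlorohydrin (4S)-5-chloro-4-hydroxy-2,2-dimethylpentanenitrile F1. Silylation (TBSCl, imidazole) gives (4S)-4-[(tert-butyldimethylsilyl)oxy]-5-chloro-2,2-dimethylpentanenitrile F2. Finkelstein exchange (NaI, 2-butanone, reflux) gives (4S)-4-[(tert-butyldimethylsilyl)oxy]-5-iodo-2,2-dimethylpentanenitrile F3. Alkylation of lithiated 3 with F3 (THF–DMPU) gives 7. The second C–C bond is thus made by alkylation with a halide on a protected alcohol instead of by a second epoxide opening in the same flask.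

Step 3. Addition of the tertiary sulfonyl carbanion to the hindered nitrile may be slow or reversible, and hydrolysis of the hindered ketimine may be slow enough to cost the silyl ether. The fallback sets out from 7 and returns at 9. Reduction of the nitrile with iBu2AlH and hydrolysis gives (4S)-4-[(tert-butyldimethylsilyl)oxy]-2,2-dimethyl-6-(phenylsulfonyl)heptanal F4. Intramolecular addition of the sulfonyl carbanion to the aldehyde (LiN(iPr)2, THF, −78 °C) gives (4S)-4-[(tert-butyldimethylsilyl)oxy]-2,2,6-trimethyl-6-(phenylsulfonyl)cyclohexan-1-ol F5. Dess–Martin oxidation of F5 gives 9.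

Step 14. Selectivity between the two C–Br bonds may be poor, 6-endo closure to the pyranone may compete, and the alkyne may homocouple. The fallback sets out from 19 and 21 and returns at 23. Acid 21 is converted (allyl bromide, K2CO3, DMF) into allyl (2E)-2,3-dibromoprop-2-enoate F6. Sonogashira coupling of 19 with F6 at the β C–Br bond gives the allyl ester of acid 22, allyl enynoate F7. Deallylation (Pd(PPh3)4, morpholine) gives acid 22, now isolated, and AgNO3-catalysed 5-exo-dig lactonization in acetone gives 23.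

Further compounds
F1 | step 1 | (4S)-5-chloro-4-hydroxy-2,2-dimethylpentanenitrile | N#CC(C)(C)C[C@H](O)CCl
F2 | step 1 | (4S)-4-[(tert-butyldimethylsilyl)oxy]-5-chloro-2,2-dimethylpentanenitrile | N#CC(C)(C)C[C@H](O[Si](C)(C)C(C)(C)C)CCl
F3 | step 1 | (4S)-4-[(tert-butyldimethylsilyl)oxy]-5-iodo-2,2-dimethylpentanenitrile | N#CC(C)(C)C[C@H](O[Si](C)(C)C(C)(C)C)CI
F4 | step 3 | (4S)-4-[(tert-butyldimethylsilyl)oxy]-2,2-dimethyl-6-(phenylsulfonyl)heptanal | O=CC(C)(C)C[C@H](O[Si](C)(C)C(C)(C)C)CC(C)S(=O)(=O)c1ccccc1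
F5 | step 3 | (4S)-4-[(tert-butyldimethylsilyl)oxy]-2,2,6-trimethyl-6-(phenylsulfonyl)cyclohexan-1-ol | OC1C(C)(S(=O)(=O)c2ccccc2)C[C@@H](O[Si](C)(C)C(C)(C)C)CC1(C)C
F6 | step 14 | allyl (2E)-2,3-dibromoprop-2-enoate | Br/C=C(/Br)C(=O)OCC=C
F7 | step 14 | allyl (2E,6E,8E,10E,12E)-15-[(4R)-4-acetoxy-2,6,6-trimethylcyclohex-1-en-1-yl]-2-bromo-6,13-dimethylpentadeca-2,6,8,10,12-pentaene-4,14-diynoate | C=CCOC(=O)/C(Br)=C\C#C/C(C)=C/C=C/C=C/C=C(C)/C#CC1=C(C)C[C@@H](OC(C)=O)CC1(C)C
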